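**Retrosynthetic overview**
1. Manniflavanone ⇐ its nona‑O‑benzyl ether (one global hydrogenolysis).
2. Key disconnection: the upper‑unit C2–aryl (B‑ring) bond, made last by catalytic asymmetric conjugate arylation of a 3‑(taxifolin‑8‑yl)chromone. This sets I‑C2 by catalyst control and I‑C3 by trans‑selective protonation in one operation. The usual deoxybenzoin build‑up and flavanone α‑arylation are avoided.
3. The interflavonoid I‑C3–II‑C8 bond is made flat (sp2–sp2) by Suzuki coupling of a 3‑iodochromone with a taxifolin‑8‑boronate.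
4. The lower unit (II‑A/C/B rings, 2R,3R) comes intact from the chiral pool, (+)‑taxifolin, and is functionalised only at C8.
5. Ring order: II‑A/C/B preformed → I‑A/C chromone ring (enaminone iodocyclisation) → biaryl‑type coupling → I‑C2/C3 stereocentres and I‑B ring last.

Assumption: from the SMILES the target is (2R,3S) in the upper unit and (2R,3R) in the lower unit, and commercial (+)‑taxifolin is the (2R,3R) enantiomer.

**Step 1**
Reactants: 1, (+)‑taxifolin
Product: 2, (2R,3R)‑5,7‑bis(benzyloxy)‑2‑[3,4‑bis(benzyloxy)phenyl]‑3‑hydroxychroman‑4‑one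
Conditions: BnBr (4.5 eq), K2CO3, DMF, rt → 50 °C, Ar
Reagents that add atoms: benzyl bromide, BrCc1ccccc1
Why: Williamson etherification alkylates only the four phenoxides and leaves the aliphatic 3‑OH; no stereocentre is formed, and the 2,3‑trans isomer is the thermodynamic one, so any reversible C3 enolisation returns it.

**Step 2**
Reactants: 2
Product: 3, (2R,3R)‑3,5,7‑tris(benzyloxy)‑2‑[3,4‑bis(benzyloxy)phenyl]chroman‑4‑one
Conditions: BnBr, Ag2O, DMF, rt, dark
Reagents that add atoms: benzyl bromide, BrCc1ccccc1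
Why: Purdie‑type silver‑oxide alkylation benzylates the α‑ketol OH without forming an enolate, so there is no C3 epimerisation, β‑elimination or ring opening.

**Step 3**
Reactants: 3
Product: 4, (2R,3R)‑3,5,7‑tris(benzyloxy)‑2‑[3,4‑bis(benzyloxy)phenyl]‑8‑iodochroman‑4‑one
Conditions: NIS (1.05 eq), TFA (cat.), MeCN/CH2Cl2, 0 °C → rt
Reagents that add atoms: N‑iodosuccinimide, O=C1CCC(=O)N1I
Why: Electrophilic aromatic iodination goes to the A ring (three O‑donors versus two on the B ring) and to C8, which is para to 5‑OBn and flanked by only one free benzyloxy group, whereas C6 sits between two; the acidic conditions leave C2/C3 untouched.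

**Step 4**
Reactants: 4
Product: 5, (2R,3R)‑3,5,7‑tris(benzyloxy)‑2‑[3,4‑bis(benzyloxy)phenyl]‑8‑(4,4,5,5‑tetramethyl‑1,3,2‑dioxaborolan‑2‑yl)chroman‑4‑one
Conditions: HBpin, Pd(OAc)2/SPhos (cat.), Et3N, dioxane, 80 °C
Reagents that add atoms: pinacolborane, CC1(C)OBOC1(C)C
Why: Masuda–Miyaura borylation with a bulky biarylphosphine handles di‑ortho‑substituted electron‑rich aryl iodides, and the amine base is too weak to open the flavanonol ring.

**Step 5**
Reactants: 6, 2′,4′,6′‑trihydroxyacetophenone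
Product: 7, 1‑[2,4‑bis(benzyloxy)‑6‑hydroxyphenyl]ethanone
Conditions: BnBr (2.1 eq), K2CO3, acetone, reflux
Reagents that add atoms: benzyl bromide, BrCc1ccccc1
Why: Williamson etherification stops at the dibenzyl ether because the last ortho‑OH is hydrogen‑bonded to the ketone and much less nucleophilic.

**Step 6**
Reactants: 7
Product: 8, (E)‑1‑[2,4‑bis(benzyloxy)‑6‑hydroxyphenyl]‑3‑(dimethylamino)prop‑2‑en‑1‑one
Conditions: DMF‑DMA, toluene, 90 °C
Reagents that add atoms: N,N‑dimethylformamide dimethyl acetal, COC(OC)N(C)C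
Why: Enaminone condensation of the methyl ketone with the amide acetal installs the future chromone C2 carbon; the E geometry follows from conjugation.

**Step 7**
Reactants: 8
Product: 9, 5,7‑bis(benzyloxy)‑3‑iodo‑4H‑chromen‑4‑one
Conditions: I2, pyridine, CHCl3, rt
Reagents that add atoms: iodine, II
Why: Gammill iodocyclisation: α‑iodination of the enaminone, 6‑endo attack by the phenol and loss of Me2NH give the 3‑iodochromone (rings I‑A/C).

**Step 8**
Reactants: 5 and 9
Product: 10, 5,7‑bis(benzyloxy)‑3‑[(2R,3R)‑3,5,7‑tris(benzyloxy)‑2‑(3,4‑bis(benzyloxy)phenyl)‑4‑oxochroman‑8‑yl]‑4H‑chromen‑4‑one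
Conditions: Pd(OAc)2/SPhos (cat.), K3PO4, toluene/H2O (10:1), 70 °C
Reagents that add atoms: none beyond reactants 5 and 9
Why: Suzuki–Miyaura coupling forms the hindered I‑C3–II‑C8 bond at the sp2 level, where SPhos tolerates 2,6‑dioxygenated boronates and 3‑iodochromones are standard isoflavone precursors; no stereocentre is formed and the mild biphasic base spares C2″/C3″.

**Step 9**
Reactants: 10 and 11, [3,4‑bis(benzyloxy)phenyl]boronic acid
Product: 12, nona‑O‑benzylmanniflavanone: (2R,3S)‑5,7‑bis(benzyloxy)‑2‑[3,4‑bis(benzyloxy)phenyl]‑3‑[(2R,3R)‑3,5,7‑tris(benzyloxy)‑2‑(3,4‑bis(benzyloxy)phenyl)‑4‑oxochroman‑8‑yl]chroman‑4‑one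
Conditions: 11 (2.5 eq), Pd(TFA)2 (10 mol %), (S)‑t‑BuPyOx (12 mol %), NH4PF6, H2O (5 eq), ClCH2CH2Cl, 60 °C; then CSA (cat.), CHCl3, rt
Reagents that add atoms: [3,4‑bis(benzyloxy)phenyl]boronic acid (11), OB(O)c1ccc(OCc2ccccc2)c(OCc2ccccc2)c1
Why: Proposed new method: this extends the known Pd(II)/pyridine‑oxazoline asymmetric conjugate addition of arylboronic acids to chromones to a 3‑aryl chromone. The cationic Ar–Pd(II)L* adds syn across C2=C3 with the aryl going to the unhindered C2–H terminus, on the face the ligand selects for simple chromones (predicted 2R, to be confirmed on the product). No syn β‑H is available, so no flavone forms, and the π‑benzyl‑stabilised Pd enolate is protonated. Acid‑catalysed enolisation then converges C3 to the diequatorial 2,3‑trans (3S) isomer without ring opening. Because unit II is enantiopure, the (2S,3R) by‑product is a diastereomer and is removed by chromatography.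

**Step 10**
Reactants: 12
Product: 13, manniflavanone
Conditions: H2 (1 atm), Pd(OH)2/C, THF/MeOH, rt; filter under Ar
Reagents that add atoms: none
Why: Catalytic hydrogenolysis cleaves all nine benzyl ethers under neutral conditions that do not enolise or open either pyranone ring, so all four stereocentres are retained.

**Compound list**
1 | (+)‑taxifolin, (2R,3R) | O=C1c2c(O)cc(O)cc2O[C@H](c2ccc(O)c(O)c2)[C@H]1O | starting material
2 | 5,7,3′,4′‑tetra‑O‑benzyl‑(2R,3R)‑taxifolin | O=C1c2c(OCc3ccccc3)cc(OCc3ccccc3)cc2O[C@H](c2ccc(OCc3ccccc3)c(OCc3ccccc3)c2)[C@H]1O | intermediate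
3 | 3,5,7,3′,4′‑penta‑O‑benzyl‑(2R,3R)‑taxifolin | O=C1c2c(OCc3ccccc3)cc(OCc3ccccc3)cc2O[C@H](c2ccc(OCc3ccccc3)c(OCc3ccccc3)c2)[C@H]1OCc6ccccc6 | intermediate
4 | 8‑iodo‑penta‑O‑benzyl‑(2R,3R)‑taxifolin | O=C1c2c(OCc3ccccc3)cc(OCc3ccccc3)c(I)c2O[C@H](c2ccc(OCc3ccccc3)c(OCc3ccccc3)c2)[C@H]1OCc6ccccc6 | intermediate
5 | 8‑(pinacolboryl)‑penta‑O‑benzyl‑(2R,3R)‑taxifolin | O=C1c2c(OCc3ccccc3)cc(OCc3ccccc3)c(B3OC(C)(C)C(C)(C)O3)c2O[C@H](c2ccc(OCc3ccccc3)c(OCc3ccccc3)c2)[C@H]1OCc6ccccc6 | intermediate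
6 | 2′,4′,6′‑trihydroxyacetophenone | CC(=O)c1c(O)cc(O)cc1O | starting material
7 | 1‑[2,4‑bis(benzyloxy)‑6‑hydroxyphenyl]ethanone | CC(=O)c1c(O)cc(OCc2ccccc2)cc1OCc1ccccc1 | intermediate
8 | (E)‑1‑[2,4‑bis(benzyloxy)‑6‑hydroxyphenyl]‑3‑(dimethylamino)prop‑2‑en‑1‑one | CN(C)/C=C/C(=O)c1c(O)cc(OCc2ccccc2)cc1OCc1ccccc1 | intermediate
9 | 5,7‑bis(benzyloxy)‑3‑iodo‑4H‑chromen‑4‑one | O=c1c(I)coc2cc(OCc3ccccc3)cc(OCc3ccccc3)c12 | intermediate
10 | 5,7‑bis(benzyloxy)‑3‑[(2R,3R)‑penta‑O‑benzyltaxifolin‑8‑yl]‑4H‑chromen‑4‑one | O=C1c2c(OCc3ccccc3)cc(OCc3ccccc3)c(-c3coc4cc(OCc5ccccc5)cc(OCc5ccccc5)c4c3=O)c2O[C@H](c2ccc(OCc3ccccc3)c(OCc3ccccc3)c2)[C@H]1OCc6ccccc6 | intermediate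
11 | [3,4‑bis(benzyloxy)phenyl]boronic acid | OB(O)c1ccc(OCc2ccccc2)c(OCc2ccccc2)c1 | starting material
12 | nona‑O‑benzylmanniflavanone, (2R,3S,2″R,3″R) | O=C1c2c(OCc3ccccc3)cc(OCc3ccccc3)c([C@@H]3C(=O)c4c(OCc5ccccc5)cc(OCc5ccccc5)cc4O[C@H]3c3ccc(OCc5ccccc5)c(OCc5ccccc5)c3)c2O[C@H](c2ccc(OCc3ccccc3)c(OCc3ccccc3)c2)[C@H]1OCc6ccccc6 | intermediate
13 | manniflavanone, (2R,3S,2″R,3″R) | O=C1c2c(O)cc(O)c([C@@H]3C(=O)c4c(O)cc(O)cc4O[C@H]3c3ccc(O)c(O)c3)c2O[C@H](c2ccc(O)c(O)c2)[C@H]1O | target

**Totals**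
Total steps: 10. Longest linear sequence: 7 (steps 1–4, 8, 9, 10).

**Three steps most likely to fail**
- **Step 9** (conjugate arylation of a hindered, electron‑rich isoflavone; reactivity and facial control are unproven). Fallback: form ring I‑C by O1–C2 closure instead. Convert iodide 4 into the deoxybenzoin by α‑arylation of O‑protected ketone 7, then run a Knoevenagel/intramolecular oxa‑Michael with 3,4‑bis(benzyloxy)benzaldehyde under a chiral bifunctional thiourea/amine. This gives the trans‑2,3‑diarylchromanone, and the two diastereomers are separated.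
- **Step 8** (Suzuki coupling of a protodeboronation‑prone di‑ortho‑oxygenated boronate). Fallback: make the I‑C3–II‑C8 bond before the chromone exists. Couple iodide 4 with the unhindered methyl of O‑MOM‑protected 7 (Pd α‑arylation, K3PO4) to give the deoxybenzoin, then deprotect and close with DMF‑DMA to the same isoflavone 10.
- **Step 3** (C8 versus C6 or B‑ring iodination). Fallback: take the C8‑halogenated lower unit from (+)‑catechin, where the regiochemistry is reliable. Tetra‑O‑benzylcatechin is brominated at C8 with NBS, 3‑O‑benzylated, and oxidised at C4 (DDQ/H2O, then Dess–Martin) to the 8‑bromo analogue of 4 with the same (2R,3R) configuration.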